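The numbers in the tables come from a simulation on assumed constants.

**Slow flask.** The midnight flask was slow: c(Sbt) fell by 0.144 M in 14 h, from a charge of 0.400 M.

| flask | Sbt | Ptn | Ctl | Pdt | time |
|---|---|---|---|---|---|
| midnight | 0.400 M | 0.800 M | 0.00800 M |  |  |
| winter | 0.400 M | 1.60 M | 0.00800 M |  |  |
| spring | 0.400 M | 0.800 M | 0.0240 M |  |  |
| summer | 0.400 M | 0.800 M | 0.00800 M | 0.120 M |  |
| dawn | 0.120 M | 0.520 M | 0.00800 M |  | 14 h |

- midnight run (time / h: [Sbt] / M): 0.56: 0.3917; 0.89: 0.3874; 1.4: 0.3822; 2.2: 0.3735; 3.5: 0.3612; 5.6: 0.3319; 8.8: 0.3018; 14: 0.2564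
- winter run (time / h: [Sbt] / M): 0.56: 0.3915; 0.89: 0.3876; 1.4: 0.3829; 2.2: 0.3713; 3.5: 0.3558; 5.6: 0.3382; 8.8: 0.3006; 14: 0.2559
- spring run (time / h: [Sbt] / M): 0.56: 0.3880; 0.89: 0.3752; 1.4: 0.3683; 2.2: 0.3476; 3.5: 0.3243; 5.6: 0.2825; 8.8: 0.2287; 14: 0.1647
- summer run (time / h: [Sbt] / M): 0.56: 0.3948; 0.89: 0.3872; 1.4: 0.3826; 2.2: 0.3724; 3.5: 0.3578; 5.6: 0.3327; 8.8: 0.3016; 14: 0.2533

(readings scatter by 0.002 M)

- Overall: Sbt + Ptn -> Pdt, with Ctl as catalyst.
- Constant volume, constant temperature.
- "The second partner" is Ptn.
- An order is taken over about fifteen percent of the charge, up and down.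

- the power of [Ctl] that the first rate follows, about the charge of the midnight run; measure it at two percent of Sbt made into Pdt
- the power of [Ptn] that the first rate follows, about the charge of the midnight run; measure it at two percent of Sbt made into Pdt
- Sbt in the dawn run at 14 h, as a share of the Sbt charged
- which of these the readings show (the by-product binds the second partner / the catalyst rests as a dimer / nothing beyond the main steps / the second partner kills the catalyst)

**Bench rule.** At the bench I would first book such a flask as a steady loss, and the midnight flask gave 0.0103 M h⁻¹. Applied to the dawn flask, this rule removes 0.144 M in 14 h, which is more than its charge of 0.120 M, so it empties that flask after 11.7 h. The border is the ratio of booked loss to charge: 0.360 for the midnight flask, but 1.20 for the dawn flask. The midnight readings also bend: the loss read 0.0111 M h⁻¹ up to 3.5 h and 0.00873 M h⁻¹ after 8.8 h, which is slower.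

**Sbt balance.** So I wrote the balance of Sbt, the limiting reagent in the dawn flask (0.120 M against 0.520 M of Ptn). The winter flask, with Ptn at 1.60 M, stood at 0.2559 M at 14 h against 0.2564 M for the midnight flask, a gap below the scatter, so I left Ptn out of the balance. From the midnight flask I read 0.0318 h⁻¹, the fractional drain, the share of the Sbt present that goes per hour at a fixed Ctl charge; this is the pseudo-first-order constant. It predicts 0.3024 M for the midnight flask at 8.8 h, and the reading there was 0.3018 M.

**Ctl charge.** The drain belongs to its Ctl charge: the spring flask, at 0.0240 M, read 0.0634 h⁻¹, twice the midnight value. That is an average power of 0.629 in Ctl, and a power below one pointed me to a dimer as the catalyst's resting state. The dawn flask has the midnight charge of 0.00800 M, so I expected 64.1% of its Sbt left at 14 h.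

**The forecast.** It gave 0.65 for Ctl, 0 for Ptn, 64% for the dawn flask, and "the catalyst rests as a dimer", on the ground that “Dawn has the same Ctl and Ptn still in the zero-order region”.

**Flask result.** The dawn flask held 63.7% of its Sbt at 14 h; the powers were 0.64 for Ctl and 0.011 for Ptn, and the answer was "the catalyst rests as a dimer".

    Ctl + Sbt → E + Lvg (9.396 M⁻¹ h⁻¹)
    E + Ptn → Pdt + Ctl (115.6 M⁻¹ h⁻¹)
    2 Ctl ⇌ Ctl2, settled at all times (193.0 M⁻¹)

Read back from the dawn flask, the drain is 0.0322 h⁻¹, against 0.0318 h⁻¹ from the midnight flask. At the same small conversion, the winter rate stood at 1.0 times the midnight rate. The drain puts half of the Sbt charge gone at 21.8 h, and in the winter flask, at the same Ctl charge, the Pdt made reached half of the Sbt charged at 21.6 h.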